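The cis C3=C4 unit of the six-membered lactone ring, flanked by carbonyl C2 and methylene C5, is read as acetylene used as a two-carbon 1,2-dianion. In one flask lithium acetylide opens a terminal epoxide, whose oxygen becomes ring O1 on C6, to make C4–C5, and the resulting metal alkynide takes up CO2 to make C2–C3. The precursor is an epoxide carrying the whole C23 chain with two 1,3-dithianes as latent ketones, assembled in two one-flask dithiane couplings with (R)-epichlorohydrin. The linear 2-ynoic acid keeps O1 and C2 apart while two hydroxyl-directed syn reductions set the remaining carbinols; semihydrogenation then closes the ring.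

Key step: step 3

Remarks:
- Locants: lactone ring O1, C2 (C=O), C3, C4, C5, C6; side chain C1′–C21′ with hydroxyls on C2′, C4′ and C6′. Open-chain intermediates are numbered as hexacos-2-ynoic acids, in which C5, C7, C9 and C11 correspond to ring C6, C2′, C4′ and C6′.
- Assumption: (R)-epichlorohydrin of high enantiomeric purity is used; it is the only source of absolute configuration.

Step 1
Reactants: 1 1,3-dithiane; 2 1-bromopentadecane; 3 (R)-epichlorohydrin
Product: 6 2-[(2R)-oxiran-2-ylmethyl]-2-pentadecyl-1,3-dithiane, via 2-pentadecyl-1,3-dithiane 4 (not isolated), via lithium chlorohydrin alkoxide 5 (not isolated)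
Conditions: n-BuLi, THF, −30 °C; 2, −30 → 0 °C; n-BuLi, −20 °C; 3, −78 → 0 °C
Reagents that add atoms: none
Why: Corey–Seebach umpolung run twice in one flask: lithiated 1 is alkylated by the primary bromide 2 to give 4, and relithiated 4 attacks the epoxide CH2 of 3 (not the C–Cl carbon) to give alkoxide 5, which closes by intramolecular Williamson displacement of chloride, so the stereocentre of 3 is carried unchanged into 6 as the future C4′.

Step 2
Reactants: 7 2-(tert-butyldimethylsilyl)-1,3-dithiane; 6 2-[(2R)-oxiran-2-ylmethyl]-2-pentadecyl-1,3-dithiane; 3 (R)-epichlorohydrin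
Product: 11 tert-butyl(dimethyl){[(2R)-1-{2-[(2R)-oxiran-2-ylmethyl]-1,3-dithian-2-yl}-3-(2-pentadecyl-1,3-dithian-2-yl)propan-2-yl]oxy}silane, via lithium alkoxide adduct 8 (not isolated), via Brook-rearranged 2-lithio-1,3-dithiane 9 (not isolated), via lithium chlorohydrin alkoxide 10 (not isolated)
Conditions: 7, t-BuLi, Et2O, −78 → −45 °C; 6, −78 → −25 °C; 3, HMPA–THF, −78 °C → rt
Reagents that add atoms: none
Why: Three-component dithiane linchpin coupling (anion relay): lithiated 7 opens 6 at its CH2 terminus to alkoxide 8, HMPA triggers a 1,4-Brook rearrangement (silyl shift from carbon to oxygen) that protects the C4′ oxygen and unveils dithianyl anion 9, which opens a second molecule of 3 at CH2 and closes via 10 to the epoxide; the future C6 centre again comes unchanged from 3, which places the C4′ and C6 oxygens 1,5-syn.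

Step 3
Reactants: 11 tert-butyl(dimethyl){[(2R)-1-{2-[(2R)-oxiran-2-ylmethyl]-1,3-dithian-2-yl}-3-(2-pentadecyl-1,3-dithian-2-yl)propan-2-yl]oxy}silane; 12 lithium acetylide–ethylenediamine complex (LiC≡CH·H2NCH2CH2NH2); 13 carbon dioxide
Product: 15 (5S)-6-{2-[(2R)-2-{[tert-butyl(dimethyl)silyl]oxy}-3-(2-pentadecyl-1,3-dithian-2-yl)propyl]-1,3-dithian-2-yl}-5-hydroxyhex-2-ynoic acid, via lithium homopropargylic alkoxide 14 (not isolated)
Conditions: 12, DMSO–THF, rt; n-BuLi, 0 °C; CO2 (13), 0 °C → rt; 1 M HCl
Reagents that add atoms: none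
Why: The acetylide carbon of 12 attacks the unsubstituted epoxide carbon of 11 in an SN2 ring opening (C4–C5 bond) to give alkoxide 14; n-BuLi, acting through LiCH2S(O)CH3 formed with the solvent, then removes the remaining alkyne proton of 14 and the alkynyllithium adds to CO2 (C2–C3 bond). The closest known reaction types are the alkynylation of terminal epoxides with lithium acetylide and the carboxylation of metal acetylides with CO2, run here in one flask so that acetylene serves as a 1,2-dianion of a two-carbon unit. No ring is closed in this step: the linear alkyne holds O1 and C2 apart, and the lactone ring is closed in step 6 by 6-exo-trig acyl substitution once the triple bond has become a cis double bond. No stereocentre is formed, and C6 keeps the configuration of the epoxide because only its CH2 neighbour is attacked. The step needs regioselective opening at the CH2 terminus, secured by the monosubstituted epoxide next to a fully substituted dithiane carbon, and C- rather than O-carboxylation, secured because the lithium alkyl carbonate formed at oxygen reverts to the alcohol on acidification while the alkynoate does not.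

Step 4
Reactants: 15 (5S)-6-{2-[(2R)-2-{[tert-butyl(dimethyl)silyl]oxy}-3-(2-pentadecyl-1,3-dithian-2-yl)propyl]-1,3-dithian-2-yl}-5-hydroxyhex-2-ynoic acid
Product: 17 (5S,9R)-5,9-dihydroxy-7,11-dioxohexacos-2-ynoic acid, via silyl ether dione 16 (not isolated)
Conditions: PhI(O2CCF3)2, MeCN–THF–H2O, 0 °C; then 48% aq. HF, 0 °C → rt
Reagents that add atoms: water, O
Why: Oxidative dithiane hydrolysis with the trivalent iodine reagent PhI(O2CCF3)2 (S-activation, attack of water, loss of the disulfide) should free both ketones at 0 °C without touching the electron-poor alkyne, and aqueous HF then cleaves the secondary silyl ether, so that each ketone has a free β-hydroxyl for the next step.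

Step 5
Reactants: 17 (5S,9R)-5,9-dihydroxy-7,11-dioxohexacos-2-ynoic acid
Product: 18 (5S,7S,9R,11R)-5,7,9,11-tetrahydroxyhexacos-2-ynoic acid
Conditions: Et2BOMe, THF–MeOH (4:1), −78 °C; NaBH4, −78 °C; MeOH co-evaporation, dilute acid work-up
Reagents that add atoms: none
Why: Two-directional Narasaka–Prasad reduction: Et2BOMe forms six-membered boron chelates between each β-hydroxyl and its ketone (C5–OH/C7=O and C9–OH/C11=O) and external axial hydride delivery gives the 1,3-syn diol at both sites; because C5 and C9 are already syn, both possible controllers of C7 are matched (the 7S descriptor reflects CIP priorities only, the array is all-syn).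

Step 6
Reactants: 18 (5S,7S,9R,11R)-5,7,9,11-tetrahydroxyhexacos-2-ynoic acid
Product: 20 (6S)-6-[(2R,4R,6R)-2,4,6-trihydroxyhenicosyl]-5,6-dihydro-2H-pyran-2-one, via (2Z)-enoic acid 19 (not isolated)
Conditions: H2 (1 atm), Pd/CaCO3–Pb(OAc)2 (Lindlar catalyst), quinoline, EtOAc–MeOH, rt; then TsOH·H2O (cat.), CH2Cl2, rt
Reagents that add atoms: none
Why: Lindlar semihydrogenation should give the (Z)-enoic acid 19 by syn addition of H2, and only its C5 hydroxyl can reach the carboxyl group through a six-membered transition state, so acid-catalysed 6-exo-trig lactonisation should close the dihydropyranone ring without any protecting group.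

Compound list
1 | 1,3-dithiane | C1CSCSC1 | starting material
2 | 1-bromopentadecane | CCCCCCCCCCCCCCCBr | starting material
3 | (R)-epichlorohydrin, (2R)-2-(chloromethyl)oxirane | ClC[C@H]1CO1 | starting material
4 | 2-pentadecyl-1,3-dithiane | CCCCCCCCCCCCCCCC1SCCCS1 | intermediate
5 | lithium (2R)-1-chloro-3-(2-pentadecyl-1,3-dithian-2-yl)propan-2-olate | CCCCCCCCCCCCCCCC1(C[C@@H]([O-])CCl)SCCCS1.[Li+] | intermediate
6 | 2-[(2R)-oxiran-2-ylmethyl]-2-pentadecyl-1,3-dithiane | CCCCCCCCCCCCCCCC1(C[C@@H]2CO2)SCCCS1 | intermediate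
7 | 2-(tert-butyldimethylsilyl)-1,3-dithiane | CC(C)(C)[Si](C)(C)C1SCCCS1 | starting material
8 | lithium (2R)-1-[2-(tert-butyldimethylsilyl)-1,3-dithian-2-yl]-3-(2-pentadecyl-1,3-dithian-2-yl)propan-2-olate | CCCCCCCCCCCCCCCC1(SCCCS1)C[C@@H]([O-])CC2(SCCCS2)[Si](C)(C)C(C)(C)C.[Li+] | intermediate
9 | {2-[(2S)-2-{[tert-butyl(dimethyl)silyl]oxy}-3-(2-pentadecyl-1,3-dithian-2-yl)propyl]-1,3-dithian-2-yl}lithium (same spatial arrangement as in 8; descriptor changes by priority only) | CCCCCCCCCCCCCCCC1(SCCCS1)C[C@@H](O[Si](C)(C)C(C)(C)C)CC2([Li])SCCCS2 | intermediate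
10 | lithium (2R)-1-{2-[(2R)-2-{[tert-butyl(dimethyl)silyl]oxy}-3-(2-pentadecyl-1,3-dithian-2-yl)propyl]-1,3-dithian-2-yl}-3-chloropropan-2-olate | CCCCCCCCCCCCCCCC1(SCCCS1)C[C@@H](O[Si](C)(C)C(C)(C)C)CC2(SCCCS2)C[C@@H]([O-])CCl.[Li+] | intermediate
11 | tert-butyl(dimethyl){[(2R)-1-{2-[(2R)-oxiran-2-ylmethyl]-1,3-dithian-2-yl}-3-(2-pentadecyl-1,3-dithian-2-yl)propan-2-yl]oxy}silane | CCCCCCCCCCCCCCCC1(SCCCS1)C[C@@H](O[Si](C)(C)C(C)(C)C)CC2(SCCCS2)C[C@@H]3CO3 | intermediate
12 | lithium acetylide–ethylenediamine complex | [Li+].[C-]#C.NCCN | starting material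
13 | carbon dioxide | O=C=O | starting material
14 | lithium (2S)-1-{2-[(2R)-2-{[tert-butyl(dimethyl)silyl]oxy}-3-(2-pentadecyl-1,3-dithian-2-yl)propyl]-1,3-dithian-2-yl}pent-4-yn-2-olate | CCCCCCCCCCCCCCCC1(SCCCS1)C[C@@H](O[Si](C)(C)C(C)(C)C)CC2(SCCCS2)C[C@@H]([O-])CC#C.[Li+] | intermediate
15 | (5S)-6-{2-[(2R)-2-{[tert-butyl(dimethyl)silyl]oxy}-3-(2-pentadecyl-1,3-dithian-2-yl)propyl]-1,3-dithian-2-yl}-5-hydroxyhex-2-ynoic acid | CCCCCCCCCCCCCCCC1(SCCCS1)C[C@@H](O[Si](C)(C)C(C)(C)C)CC2(SCCCS2)C[C@@H](O)CC#CC(=O)O | intermediate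
16 | (5S,9R)-9-{[tert-butyl(dimethyl)silyl]oxy}-5-hydroxy-7,11-dioxohexacos-2-ynoic acid | CCCCCCCCCCCCCCCC(=O)C[C@@H](O[Si](C)(C)C(C)(C)C)CC(=O)C[C@@H](O)CC#CC(=O)O | intermediate
17 | (5S,9R)-5,9-dihydroxy-7,11-dioxohexacos-2-ynoic acid | CCCCCCCCCCCCCCCC(=O)C[C@@H](O)CC(=O)C[C@@H](O)CC#CC(=O)O | intermediate
18 | (5S,7S,9R,11R)-5,7,9,11-tetrahydroxyhexacos-2-ynoic acid (all-syn) | CCCCCCCCCCCCCCC[C@@H](O)C[C@@H](O)C[C@@H](O)C[C@@H](O)CC#CC(=O)O | intermediate
19 | (2Z,5S,7S,9R,11R)-5,7,9,11-tetrahydroxyhexacos-2-enoic acid | CCCCCCCCCCCCCCC[C@@H](O)C[C@@H](O)C[C@@H](O)C[C@@H](O)C/C=C\C(=O)O | intermediate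
20 | (6S)-6-[(2R,4R,6R)-2,4,6-trihydroxyhenicosyl]-5,6-dihydro-2H-pyran-2-one | CCCCCCCCCCCCCCC[C@@H](O)C[C@@H](O)C[C@@H](O)C[C@@H]1CC=CC(=O)O1 | target

Total steps: 6. Longest linear sequence: 6 steps (from 1 to 20).

Steps most likely to fail

Step 4. As both ketones are set free in an acidic aqueous medium, intramolecular aldol condensation of the 1,5-dione and β-dehydration can compete, and oxidative cleavage of the second dithiane may lag behind the first. The fallback sets out from 15 and comes back at 17. The same trivalent iodine reagent PhI(O2CCF3)2 is used in methanol, where each dithiane should be converted into a dimethyl ketal, giving (5S,9R)-9-{[tert-butyl(dimethyl)silyl]oxy}-5-hydroxy-7,7,11,11-tetramethoxyhexacos-2-ynoic acid F2. F2 has no enolisable carbonyl and can be purified. A single mild stage (aq. HF, MeCN, 0 °C) then hydrolyses both ketals and the silyl ether to 17, which is reduced at once.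

Step 5. Facial selectivity at C11 may erode if the C9 hydroxyl, which flanks both carbonyls, is drawn into the boron chelate on the C7 side, and the free acid consumes boron reagent and hydride. The fallback sets out from 15 and comes back at 18. Step 4 is stopped before the HF stage so that 16 is isolated. With the C9 oxygen still silylated only the C5 hydroxyl can form a chelate, so Et2BOMe/NaBH4 at −78 °C should reduce the C7 carbonyl alone to (5S,7S,9S)-9-{[tert-butyl(dimethyl)silyl]oxy}-5,7-dihydroxy-11-oxohexacos-2-ynoic acid F3. Aqueous HF in MeCN then frees the C9 hydroxyl to give (5S,7S,9S)-5,7,9-trihydroxy-11-oxohexacos-2-ynoic acid F4. A second Et2BOMe/NaBH4 reduction, now directed by C9–OH alone, gives 18. The 9S descriptors in F3 and F4 reflect priorities only.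

Step 3. Metalation of the alkyne terminus of 14 may be incomplete in the amine-containing medium, so that part of the material is quenched without carboxylation, and the strongly basic medium may cause silyl loss. The fallback sets out from 11 and comes back at 15. Ethyl propiolate is lithiated (n-BuLi, THF, −78 °C) and added to 11 in the presence of BF3·OEt2, an established alkynylation of terminal epoxides that brings in C2–C4 as one three-carbon nucleophile. It should give ethyl (5S)-6-{2-[(2R)-2-{[tert-butyl(dimethyl)silyl]oxy}-3-(2-pentadecyl-1,3-dithian-2-yl)propyl]-1,3-dithian-2-yl}-5-hydroxyhex-2-ynoate F1. Saponification (LiOH, THF–H2O, 0 °C) then gives 15.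

Further compounds
F1 | step 3 | ethyl (5S)-6-{2-[(2R)-2-{[tert-butyl(dimethyl)silyl]oxy}-3-(2-pentadecyl-1,3-dithian-2-yl)propyl]-1,3-dithian-2-yl}-5-hydroxyhex-2-ynoate | CCCCCCCCCCCCCCCC1(SCCCS1)C[C@@H](O[Si](C)(C)C(C)(C)C)CC2(SCCCS2)C[C@@H](O)CC#CC(=O)OCC
F2 | step 4 | (5S,9R)-9-{[tert-butyl(dimethyl)silyl]oxy}-5-hydroxy-7,7,11,11-tetramethoxyhexacos-2-ynoic acid | CCCCCCCCCCCCCCCC(OC)(OC)C[C@@H](O[Si](C)(C)C(C)(C)C)CC(OC)(OC)C[C@@H](O)CC#CC(=O)O
F3 | step 5 | (5S,7S,9S)-9-{[tert-butyl(dimethyl)silyl]oxy}-5,7-dihydroxy-11-oxohexacos-2-ynoic acid | CCCCCCCCCCCCCCCC(=O)C[C@@H](O[Si](C)(C)C(C)(C)C)C[C@@H](O)C[C@@H](O)CC#CC(=O)O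
F4 | step 5 | (5S,7S,9S)-5,7,9-trihydroxy-11-oxohexacos-2-ynoic acid | CCCCCCCCCCCCCCCC(=O)C[C@@H](O)C[C@@H](O)C[C@@H](O)CC#CC(=O)O
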